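**Plan**

1. Numbering (daucane): C1 is the quaternary methyl carbon, C5 the ring-fusion CH, C4 the isopropyl carbinol, C6 the ester carbon, C8/C9 the methylidene and carbinol carbons of the seven-membered ring.
2. Retrosynthesis: the C8(=CH2)/C9–OH allylic alcohol goes back to the 8α,9α-epoxide of a C8=C9 alkene and the aryl ester is cut, giving jaeschkeanadiol. The seven-membered ring is then cut at C8=C9 (metathesis) and at C6–C7 (methallyl addition to a C6 aldehyde).
3. The cyclopentane is cut at C1–C2 and C4–C5. The C4 carbinol is 1,3 to C6 across C5 (aldol pattern) and C1 is β to C6 (homoenolate pattern). C6–C5–C1 is therefore an enal used with inverted polarity, and C2–C3–C4(iPr) is isopropyl vinyl ketone. The C4–O–C6 β-lactone left by the annulation is a temporary ring.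
4. Forward: the cyclopentane is built first, then the lactone is opened to the C6 aldehyde, then methallylation and metathesis close the seven-membered ring. The trans ring fusion is thus fixed by substituents already on the cyclopentane, not by a ring closure. Esterification, epoxidation, epoxide-to-allylic-alcohol isomerisation and desilylation follow.
5. Stereochemistry: C1, C5 and C4 come from the chiral triazolylidene, the E geometry of the enal and the cis-locked lactone. C6 comes from chelate-controlled addition, and C9 from epoxidation anti to the angular methyl. No stereocentre is touched afterwards.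

Key step: step 3

Assumption: the (5aS,10bR) triazolium salt is taken to give 8 in the configuration drawn; if its sense of induction is the opposite one, the (5aR,10bS) salt is used and nothing else changes.

**Route**

Step 1
Reactants: 1 pent-1-en-4-yne
Product: 3 (2E)-3-methylhexa-2,5-dien-1-ol, via alkenylalane 2 (not isolated)
Conditions: AlMe3, Cp2ZrCl2 (cat.), CH2Cl2, 0 °C to rt; then (CH2O)n, THF, 0 °C to rt; aq. HCl
Reagents that add atoms: trimethylaluminium C[Al](C)C; formaldehyde (as paraformaldehyde) C=O
Why: Negishi zirconium-catalysed carboalumination should add CH3 and Al syn across the terminal alkyne with Al on the terminal carbon, and hydroxymethylation of the alkenylalane with retention then fixes the 2E geometry (CH2OH cis to CH3, trans to allyl) while the isolated alkene stays untouched.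

Step 2
Reactants: 3 (2E)-3-methylhexa-2,5-dien-1-ol
Product: 4 (2E)-3-methylhexa-2,5-dienal
Conditions: MnO2 (activated, excess), CH2Cl2, rt
Reagents that add atoms: none
Why: Allylic alcohol oxidation with MnO2 is neutral and should give the enal without moving the skipped double bond or changing the 2E geometry.

Step 3
Reactants: 4 (2E)-3-methylhexa-2,5-dienal; 5 4-methylpent-1-en-3-one (isopropyl vinyl ketone)
Product: 8 (1R,2R,5R)-2-methyl-5-(propan-2-yl)-2-(prop-2-en-1-yl)-6-oxabicyclo[3.2.0]heptan-7-one, via azolium enolate 6 (not isolated), via azolium aldolate 7 (not isolated)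
Conditions: (5aS,10bR)-2-mesityl-5a,10b-dihydro-4H,6H-indeno[2,1-b][1,2,4]triazolo[4,3-d][1,4]oxazin-2-ium chloride (10 mol%), DBU (15 mol%), ClCH2CH2Cl, 0 °C to rt, 5 added slowly
Reagents that add atoms: none
Why: Proposed new method: the triazolylidene adds to the aldehyde of 4 to give a conjugated enaminol whose β-carbon (a homoenolate) adds to the unsubstituted CH2 terminus of 5; tautomerisation leaves azolium enolate 6, which closes the cyclopentane onto the isopropyl ketone by a 5-(enolexo)-exo-trig aldol addition to give alkoxide 7, and 7 acylates itself on the acyl azolium in a 4-exo-trig closure that forms the β-lactone and releases the catalyst. The closest known reaction type is the carbene-catalysed homoenolate annulation of β-monosubstituted enals with enones to cyclopentane-fused β-lactones (or the cyclopentenes derived from them by loss of CO2), together with carbene-catalysed homoenolate additions of β,β-disubstituted enals; new here are the quaternary carbon made in the annulation and the alkyl vinyl ketone partner, which is reasonable because the hindered carbon is the nucleophile and the accepting carbon is unsubstituted. C1 is set by the catalyst, whose indane wall leaves one face of the planar enaminol open, while the E geometry of 4 decides where methyl and allyl point. C5 is set in the aldol step on the open face of the catalyst-bound enolate, so the three-carbon unit is delivered to one face of the former C=C bond and the allyl group (trans to CHO in 4, and the larger group) should end trans to the lactone carbonyl. C4 follows because only the alkoxide cis to the acyl azolium can lactonise, the other aldolate reverting by retro-aldol. The step needs homoenolate C–C bond formation to win over acyl-anion addition (Stetter or benzoin products), over protonation to the enolate, and over base-induced conjugation of the skipped diene; the N-mesityl triazolium, catalytic DBU and slow addition of 5 are chosen for that, and a fully alkyl-substituted β-lactone should not lose CO2 at room temperature.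

Step 4
Reactants: 8 β-lactone
Product: 9 (1R,2S,3R)-2-(hydroxymethyl)-3-methyl-1-(propan-2-yl)-3-(prop-2-en-1-yl)cyclopentan-1-ol
Conditions: LiAlH4, Et2O, 0 °C
Reagents that add atoms: none
Why: Hydride reduction should open the strained lactone by acyl–oxygen cleavage to the 1,3-diol, so the C4–O bond and all three stereocentres are untouched and the alkene is inert.

Step 5
Reactants: 9 diol
Product: 10 (1R,2R,5R)-2-hydroxy-5-methyl-2-(propan-2-yl)-5-(prop-2-en-1-yl)cyclopentane-1-carbaldehyde
Conditions: TEMPO (cat.), PhI(OAc)2, CH2Cl2, rt
Reagents that add atoms: none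
Why: Oxoammonium (TEMPO) oxidation should convert only the primary alcohol, since the tertiary one cannot be oxidised, and the near-neutral medium should avoid retro-aldol cleavage and epimerisation at C5.

Step 6
Reactants: 10 β-hydroxy aldehyde
Product: 11 (1R,2S,3R)-2-[(1S)-1-hydroxy-3-methylbut-3-en-1-yl]-3-methyl-1-(propan-2-yl)-3-(prop-2-en-1-yl)cyclopentan-1-ol
Conditions: indium powder, 3-bromo-2-methylprop-1-ene, THF–H2O (1:1), rt
Reagents that add atoms: 3-bromo-2-methylprop-1-ene CC(=C)CBr
Why: In this Barbier allylation the metal should bridge the aldehyde oxygen and the cis C4 hydroxyl, and in that chelate one face of the carbonyl is covered by the quaternary C1 while the other faces only H5, so the methallyl group should add from the open face and give the (S)-carbinol at C6.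

Step 7
Reactants: 11 diene diol
Product: 12 jaeschkeanadiol
Conditions: second-generation Grubbs catalyst RuCl2(=CHPh)(H2IMes)(PCy3) (5 mol%), CH2Cl2 (dilute), 40 °C
Reagents that add atoms: none
Why: Ring-closing metathesis between the allyl group on C1 and the methallyl group on C6 should close the cycloheptene with its trisubstituted C8=C9 bond and lose ethene; the trans fusion is already fixed by the trans arrangement of the two arms and no stereocentre is formed.

Step 8
Reactants: 12 jaeschkeanadiol; 13 4-[(tert-butyldimethylsilyl)oxy]benzoic acid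
Product: 14 O-silyl ferutinin
Conditions: EDC·HCl, DMAP, CH2Cl2, rt
Reagents that add atoms: none
Why: Steglich esterification should acylate the secondary C6 hydroxyl only, because the tertiary C4 hydroxyl is too hindered, and the C–O bond at C6 is not broken so its configuration is kept.

Step 9
Reactants: 14 O-silyl ferutinin
Product: 15 8α,9α-epoxide of 14
Conditions: mCPBA, NaHCO3, CH2Cl2, 0 °C
Reagents that add atoms: 3-chloroperoxybenzoic acid OOC(=O)c1cccc(Cl)c1
Why: Prilezhaev epoxidation of the only alkene should take place on the α face, because the angular methyl on the β face covers C9/C10, and this sets C8 and C9 together.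

Step 10
Reactants: 15 epoxide
Product: 16 O-silyl ferugin
Conditions: Et2AlCl, LiTMP (forms Et2Al(TMP), 4 equiv), toluene, 0 °C; aq. potassium sodium tartrate
Reagents that add atoms: none
Why: In this base-promoted epoxide-to-allylic-alcohol isomerisation the aluminium amide should bind the epoxide oxygen and remove a proton of the C8 methyl group in a syn elimination, which opens the tertiary C8–O bond, keeps the C9–O bond with its α configuration and places the double bond exocyclic, while the hindered amide should not add to the aryl ester.

Step 11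
Reactants: 16 O-silyl ferugin
Product: 17 ferugin
Conditions: Bu4NF, AcOH, THF, 0 °C
Reagents that add atoms: none
Why: Buffered fluoride should cleave the aryl silyl ether alone and leave the benzoate, the allylic alcohol and the tertiary alcohol as they are.

**Compound list**

1 | pent-1-en-4-yne | C#CCC=C | starting material
2 | dimethyl[(1E)-2-methylpenta-1,4-dien-1-yl]alumane | C[Al](C)/C=C(\C)CC=C | intermediate
3 | (2E)-3-methylhexa-2,5-dien-1-ol | OC/C=C(\C)CC=C | intermediate
4 | (2E)-3-methylhexa-2,5-dienal | O=C/C=C(\C)CC=C | intermediate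
5 | 4-methylpent-1-en-3-one (isopropyl vinyl ketone) | C=CC(=O)C(C)C | starting material
6 | azolium enolate: (Z)-enolate of the (3R)-3,7-dimethyl-6-oxo-3-(prop-2-en-1-yl)octanoyl unit bound to C3 of the (5aS,10bR)-2-mesityl triazolium (zwitterion) | CC(C)C(=O)CC[C@](C)(CC=C)/C=C(\[O-])c1n2[C@@H]3c4ccccc4C[C@@H]3OCc2n[n+]1-c5c(C)cc(C)cc5C | intermediate
7 | azolium aldolate: (1R,2R,5R)-5-methyl-2-oxido-2-(propan-2-yl)-5-(prop-2-en-1-yl)cyclopentane-1-carbonyl unit bound to C3 of the same triazolium (zwitterion) | O=C(c1n2[C@@H]3c4ccccc4C[C@@H]3OCc2n[n+]1-c5c(C)cc(C)cc5C)[C@@H]6[C@](C)(CC[C@@]6([O-])C(C)C)CC=C | intermediate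
8 | (1R,2R,5R)-2-methyl-5-(propan-2-yl)-2-(prop-2-en-1-yl)-6-oxabicyclo[3.2.0]heptan-7-one (methyl cis, allyl trans to the lactone carbonyl) | O=C1[C@@H]2[C@](C)(CC[C@@]2(O1)C(C)C)CC=C | intermediate
9 | (1R,2S,3R)-2-(hydroxymethyl)-3-methyl-1-(propan-2-yl)-3-(prop-2-en-1-yl)cyclopentan-1-ol | OC[C@@H]1[C@](C)(CC[C@@]1(O)C(C)C)CC=C | intermediate
10 | (1R,2R,5R)-2-hydroxy-5-methyl-2-(propan-2-yl)-5-(prop-2-en-1-yl)cyclopentane-1-carbaldehyde | O=C[C@@H]1[C@](C)(CC[C@@]1(O)C(C)C)CC=C | intermediate
11 | (1R,2S,3R)-2-[(1S)-1-hydroxy-3-methylbut-3-en-1-yl]-3-methyl-1-(propan-2-yl)-3-(prop-2-en-1-yl)cyclopentan-1-ol | C=C(C)C[C@H](O)[C@@H]1[C@](C)(CC[C@@]1(O)C(C)C)CC=C | intermediate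
12 | jaeschkeanadiol, (3R,3aS,4S,8aR)-6,8a-dimethyl-3-(propan-2-yl)-1,2,3,3a,4,5,8,8a-octahydroazulene-3,4-diol | CC1=CC[C@@]2(C)CC[C@@](O)(C(C)C)[C@@H]2[C@@H](O)C1 | intermediate
13 | 4-[(tert-butyldimethylsilyl)oxy]benzoic acid | O=C(O)c1ccc(O[Si](C)(C)C(C)(C)C)cc1 | starting material
14 | O-silyl ferutinin, [(3R,3aS,4S,8aR)-3-hydroxy-6,8a-dimethyl-3-(propan-2-yl)-1,2,3,3a,4,5,8,8a-octahydroazulen-4-yl] 4-[(tert-butyldimethylsilyl)oxy]benzoate | CC1=CC[C@@]2(C)CC[C@@](O)(C(C)C)[C@@H]2[C@@H](OC(=O)c3ccc(O[Si](C)(C)C(C)(C)C)cc3)C1 | intermediate
15 | 8α,9α-epoxide of 14 (oxirane oxygen on the face opposite the angular methyl) | C[C@@]12C[C@H](OC(=O)c4ccc(O[Si](C)(C)C(C)(C)C)cc4)[C@@H]3[C@](C)(CC[C@@]3(O)C(C)C)C[C@@H]1O2 | intermediate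
16 | O-silyl ferugin, [(3R,3aS,4S,7S,8aR)-3,7-dihydroxy-8a-methyl-6-methylidene-3-(propan-2-yl)decahydroazulen-4-yl] 4-[(tert-butyldimethylsilyl)oxy]benzoate | C=C1C[C@H](OC(=O)c3ccc(O[Si](C)(C)C(C)(C)C)cc3)[C@@H]2[C@](C)(CC[C@@]2(O)C(C)C)C[C@@H]1O | intermediate
17 | ferugin, [(3R,3aS,4S,7S,8aR)-3,7-dihydroxy-8a-methyl-6-methylidene-3-(propan-2-yl)decahydroazulen-4-yl] 4-hydroxybenzoate | C=C1C[C@H](OC(=O)c2ccc(O)cc2)[C@@H]2[C@](C)(CC[C@@]2(O)C(C)C)C[C@@H]1O | target

**Step count and risks**

Total step count: 11. Longest linear sequence: 11 steps (1 to 17); 5 and 13 are bought.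

Steps most likely to fail:

Step 3. Several processes could divert it: slow C–C bond formation at the fully substituted β-carbon, acyl-anion addition to the vinyl ketone, protonation of the homoenolate to the enolate, base-induced migration of the skipped double bond, and an untested level or sense of asymmetric induction. The fallback uses known auxiliary chemistry, sets out from 4 and comes back at 9. Pinnick oxidation of 4 (NaClO2, NaH2PO4, 2-methylbut-2-ene) should give (2E)-3-methylhexa-2,5-dienoic acid F1. Coupling through the pivaloyl mixed anhydride with lithiated 4-benzyl-1,3-oxazolidin-2-one (whichever enantiomer gives the (3R) adduct F4) should give 4-benzyl-3-[(2E)-3-methylhexa-2,5-dienoyl]-1,3-oxazolidin-2-one F2. The Grignard reagent of 2-(2-bromoethyl)-2-(propan-2-yl)-1,3-dioxolane F3 (made from 5 with HBr, then ethane-1,2-diol) would be added with CuBr·SMe2 to the magnesium-chelated imide on the face away from the benzyl group. This should give 4-benzyl-3-{(3R)-3-methyl-3-[2-(2-isopropyl-1,3-dioxolan-2-yl)ethyl]hex-5-enoyl}-1,3-oxazolidin-2-one F4. Aqueous acid should then free the ketone to give 4-benzyl-3-[(3R)-3,7-dimethyl-6-oxo-3-(prop-2-en-1-yl)octanoyl]-1,3-oxazolidin-2-one F5. The chelated sodium Z-enolate (NaN(SiMe3)2, THF, −78 °C) should close onto the ketone on the face away from benzyl to give 4-benzyl-3-{[(1R,2R,5R)-2-hydroxy-5-methyl-2-(propan-2-yl)-5-(prop-2-en-1-yl)cyclopentyl]carbonyl}-1,3-oxazolidin-2-one F6. LiBH4 should then remove the auxiliary and give diol 9.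

Step 10. Proton removal could occur at C7 instead of the methyl group (endocyclic alkene), or the amide base could attack the ester. The fallback sets out from 15 and comes back at 16, replacing the two-electron syn elimination by a one-electron opening. The trivalent titanium reagent Cp2TiCl (from Cp2TiCl2 and Mn dust, THF, rt) should cleave the tertiary C8–O bond homolytically, and a second equivalent should take a hydrogen atom from the methyl group to give 16 directly under neutral conditions that tolerate the ester; no new compound arises (F0).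

Step 9. Facial selectivity could be poor or reversed if the α-oriented ester side of the ring hinders the peracid more than the angular methyl does. The fallback sets out from 14 and comes back at 15, and inverts the facial outcome by anti addition. N-Bromosuccinimide in aqueous THF should form the bromonium ion on the face the peracid prefers, and water should open it at the tertiary C8 from the other face. For a β-face preference this gives the 9β-bromo-8α-hydroxy bromohydrin of 14, F7. NaH in THF should then close the 8α-alkoxide onto C9 with inversion to give the α-epoxide 15.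

Further compounds
F1 | step 3 | (2E)-3-methylhexa-2,5-dienoic acid | OC(=O)/C=C(\C)CC=C
F2 | step 3 | 4-benzyl-3-[(2E)-3-methylhexa-2,5-dienoyl]-1,3-oxazolidin-2-one (auxiliary stereochemistry not shown here or in F4–F6) | O=C(/C=C(\C)CC=C)N1C(Cc2ccccc2)COC1=O
F3 | step 3 | 2-(2-bromoethyl)-2-(propan-2-yl)-1,3-dioxolane | BrCCC1(C(C)C)OCCO1
F4 | step 3 | 4-benzyl-3-{(3R)-3-methyl-3-[2-(2-isopropyl-1,3-dioxolan-2-yl)ethyl]hex-5-enoyl}-1,3-oxazolidin-2-one | O=C(C[C@@](C)(CC=C)CCC1(C(C)C)OCCO1)N2C(Cc3ccccc3)COC2=O
F5 | step 3 | 4-benzyl-3-[(3R)-3,7-dimethyl-6-oxo-3-(prop-2-en-1-yl)octanoyl]-1,3-oxazolidin-2-one | O=C(C[C@@](C)(CC=C)CCC(=O)C(C)C)N1C(Cc2ccccc2)COC1=O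
F6 | step 3 | 4-benzyl-3-{[(1R,2R,5R)-2-hydroxy-5-methyl-2-(propan-2-yl)-5-(prop-2-en-1-yl)cyclopentyl]carbonyl}-1,3-oxazolidin-2-one | O=C([C@@H]1[C@](C)(CC[C@@]1(O)C(C)C)CC=C)N2C(Cc3ccccc3)COC2=O
F7 | step 9 | 9β-bromo-8α-hydroxy bromohydrin of 14 | C[C@@]1(O)C[C@H](OC(=O)c3ccc(O[Si](C)(C)C(C)(C)C)cc3)[C@@H]2[C@](C)(CC[C@@]2(O)C(C)C)C[C@H]1Br
F0 | step 10 | none | none
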